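Ring A is cut across C3–C4 and C5–C6. Its run of three oxygens (C6–OH, C1–OMe, C2–OH) next to an unsubstituted C3 can be traced to a diene made from methyl 2-methoxyacetoacetate, and the neighbouring carbon substituents at C4 (C8) and C5 (C7, leading to ring B) to the two ends of an alkyne. One Diels–Alder benzannulation of bis(silyloxy)diene 15 with ring B ynone 9, finished by mild acid, makes both bonds, closes and aromatises ring A and delivers the two phenols free beside the intact methyl ether. Ynone 9 carries the dibromocatechol and the C8 oxygen as TBS ethers; its C7 carbonyl directs the regiochemistry and is removed afterwards.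

Key step: step 9

Remarks on the chemistry
- Numbering: ring A is C1 (OMe), C2 (OH), C3 (H), C4 (carries C8, the CH2OH carbon), C5 (carries C7, the bridging CH2), C6 (OH). Ring B is C1' (on C7), C2' and C3' (Br), C4' and C5' (OH), C6' (H). TBS = tert-butyldimethylsilyl, TMS = trimethylsilyl.
- The target has no stereocentre. Compounds 8, 12 and 16 are racemic and their stereocentres are lost again. Alkene geometry in 13, 15 and 19 is not controlled and does not matter.
- All three protected hydroxyls are silyl ethers. Benzyl ethers on ring B would need hydrogenolysis, which endangers the C–Br bonds, or a boron trihalide. The Lewis acid would ionise the C8–O bond para to the C1 methoxy group, with Friedel–Crafts closure onto C6', and could demethylate C1, which is flanked by two hydroxyls. Base and buffered fluoride avoid both.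
- C8–O stays silylated until C7 is reduced, because a free C8–OH could add to the quinone methide of step 10.

Step 1
Reactants: 1 vanillin (4-hydroxy-3-methoxybenzaldehyde)
Product: 3 2,3-dibromo-4-hydroxy-5-methoxybenzaldehyde, via 5-bromovanillin 2 (not isolated)
Conditions: Br2 (1.05 equiv), AcOH, rt; then Fe powder (cat.), Br2 (1.3 equiv), 50 °C; pour into water
Reagents that add atoms: bromine, BrBr
Why: Electrophilic aromatic bromination goes first ortho to the free phenol (C5 of vanillin) and then, with FeBr3 formed in situ, at C6 para to the methoxy group, the only remaining oxygen-activated position that is not wedged between the formyl and methoxy groups.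

Step 2
Reactants: 3 2,3-dibromo-4-hydroxy-5-methoxybenzaldehyde
Product: 4 2,3-dibromo-4,5-dihydroxybenzaldehyde
Conditions: BBr3 (2.5 equiv), CH2Cl2, −78 °C to rt; ice water
Reagents that add atoms: none
Why: Lewis-acid ether cleavage, in which bromide removes the methyl group of the boron-complexed guaiacol by SN2, while the aldehyde and the aryl bromides come back unchanged on hydrolysis.

Step 3
Reactants: 4 2,3-dibromo-4,5-dihydroxybenzaldehyde
Product: 5 4,5-bis(tert-butyldimethylsilyloxy)-2,3-dibromobenzaldehyde
Conditions: TBSCl (2.5 equiv), imidazole (5 equiv), DMF, rt to 40 °C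
Reagents that add atoms: tert-butyldimethylsilyl chloride, CC(C)(C)[Si](C)(C)Cl
Why: Imidazole-promoted O-silylation of both phenols gives base- and fluoride-labile ethers that can later be removed without touching C–Br or the C8–O bond.

Step 4
Reactants: 6 tert-butyldimethyl(prop-2-yn-1-yloxy)silane; 5 4,5-bis(tert-butyldimethylsilyloxy)-2,3-dibromobenzaldehyde
Product: 8 1-[4,5-bis(tert-butyldimethylsilyloxy)-2,3-dibromophenyl]-4-(tert-butyldimethylsilyloxy)but-2-yn-1-ol (racemic), via lithium acetylide 7 (not isolated)
Conditions: 6 (1.3 equiv), n-BuLi (1.2 equiv), THF, −78 °C; then 5, −78 °C; AcOH quench at −78 °C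
Reagents that add atoms: none
Why: 1,2-Addition of a lithium acetylide to an aryl aldehyde, with the alkyne in slight excess over n-BuLi so that no alkyllithium is left to exchange with the aryl bromides; the carbinol stereocentre forms as a racemate and is removed in step 5.

Step 5
Reactants: 8 1-[4,5-bis(tert-butyldimethylsilyloxy)-2,3-dibromophenyl]-4-(tert-butyldimethylsilyloxy)but-2-yn-1-ol
Product: 9 1-[4,5-bis(tert-butyldimethylsilyloxy)-2,3-dibromophenyl]-4-(tert-butyldimethylsilyloxy)but-2-yn-1-one
Conditions: activated MnO2 (excess), CH2Cl2, rt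
Reagents that add atoms: none
Why: MnO2 oxidation of a doubly activated (benzylic and propargylic) alcohol to the ynone under neutral conditions that spare all three silyl ethers.

Step 6
Reactants: 10 methyl methoxyacetate
Product: 12 methyl 2-methoxy-3-oxobutanoate (racemic), via lithium ester enolate 11 (not isolated)
Conditions: 10 (2.0 equiv), LiN(iPr)2 (commercial solution, 2.0 equiv), THF, −78 °C; AcCl (1.0 equiv), −78 °C; 1 M HCl
Reagents that add atoms: acetyl chloride, CC(=O)Cl
Why: Crossed Claisen acylation of a preformed ester enolate by an acid chloride, the second equivalent of enolate taking up the acidic proton of the product; the new stereocentre is racemic and becomes sp2 in step 7.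

Step 7
Reactants: 12 methyl 2-methoxy-3-oxobutanoate
Product: 13 methyl 2-methoxy-3-(trimethylsilyloxy)but-2-enoate
Conditions: Me3SiCl (1.5 equiv), Et3N (1.6 equiv), toluene, rt, 2–3 d; filtration under argon, distillation
Reagents that add atoms: chlorotrimethylsilane, C[Si](C)(C)Cl
Why: Amine-mediated enolisation and O-silylation of a beta-keto ester gives the conjugated silyl enol ether, the standard first stage of bis(silyloxy)diene preparation.

Step 8
Reactants: 13 methyl 2-methoxy-3-(trimethylsilyloxy)but-2-enoate
Product: 15 1,2-dimethoxy-1,3-bis(trimethylsilyloxy)buta-1,3-diene, via lithium dienolate 14 (not isolated)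
Conditions: LiN(iPr)2 (commercial solution, 1.2 equiv), THF, −78 °C; Me3SiCl (1.3 equiv), −78 °C to rt; pentane, filtration under argon; used without chromatography
Reagents that add atoms: chlorotrimethylsilane, C[Si](C)(C)Cl
Why: Kinetic deprotonation of the gamma-methyl group gives the extended ester dienolate, which the chlorosilane traps on oxygen (silyl ketene acetal formation) to give the 1-alkoxy-1,3-bis(silyloxy)diene; either ketene acetal geometry is usable.

Step 9
Reactants: 15 1,2-dimethoxy-1,3-bis(trimethylsilyloxy)buta-1,3-diene; 9 1-[4,5-bis(tert-butyldimethylsilyloxy)-2,3-dibromophenyl]-4-(tert-butyldimethylsilyloxy)but-2-yn-1-one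
Product: 17 [4,5-bis(tert-butyldimethylsilyloxy)-2,3-dibromophenyl][6-(tert-butyldimethylsilyloxymethyl)-2,4-dihydroxy-3-methoxyphenyl]methanone, via cyclohexa-1,4-diene cycloadduct 16 (not isolated)
Conditions: 15 (2 equiv), toluene, 80 °C, sealed tube; then 10% aq. citric acid, THF, 0 °C to rt
Reagents that add atoms: none
Why: The electron-rich diene 15 adds to the electron-poor alkyne of 9 in a normal-electron-demand [4+2] cycloaddition (concerted but asynchronous, or Michael-type addition followed by ring closure), its CH2 terminus, which has the largest HOMO coefficient, bonding to the alkyne carbon beta to the C7 carbonyl (C4) and its ketene acetal carbon to the alpha carbon (C5). The closest known reaction type is the Diels–Alder benzannulation of 1-alkoxy-1,3-bis(silyloxy)buta-1,3-dienes with alkynones and alkynoates to 2-acylresorcinols and 2,4-dihydroxybenzoates. Ring A closes by intermolecular [4+2] cycloaddition, C3–C4 and C5–C6 both being formed in this operation, to give cyclohexa-1,4-diene 16, whose mixed methyl silyl ketal at C6 is hydrolysed by the dilute acid to a ketone with loss of methanol, after which enolisation gives the arene. No stereocentre is created in the product, and C6 of 16 is racemic and transient. The step needs regioselectivity, secured by the conjugating C7 carbonyl that makes C4 the electrophilic alkyne carbon, and the correct aromatisation mode (C6–OH, not C6–OMe), secured by cleaving the O–Si bond with acid before any thermal loss of silanol. Neutral heating should leave the aryl bromides, the three TBS ethers and the C1 methyl ether untouched.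

Step 10
Reactants: 17 [4,5-bis(tert-butyldimethylsilyloxy)-2,3-dibromophenyl][6-(tert-butyldimethylsilyloxymethyl)-2,4-dihydroxy-3-methoxyphenyl]methanone
Product: 21 3,4-dibromo-5-{[6-(tert-butyldimethylsilyloxymethyl)-2,4-dihydroxy-3-methoxyphenyl]methyl}benzene-1,2-diol, via bis(ethyl carbonate) ketone 18 (not isolated), via ortho-quinone methide 19 (not isolated), via monocarbonate diarylmethane 20 (not isolated)
Conditions: ClCO2Et (2.5 equiv), Et3N (2.6 equiv), THF, 0 °C; filter; NaBH4 (excess), THF–H2O, 0 °C to rt; then 2 M NaOH, MeOH, rt, under argon; AcOH to pH 6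
Reagents that add atoms: none
Why: Reductive deoxygenation of an ortho-hydroxyaryl ketone through its aryl carbonate: acylation of both phenols frees the chelated C7 carbonyl for borohydride reduction, the resulting alkoxide takes over the C6 carbonate and 1,4-elimination gives ortho-quinone methide 19, which hydride reduces at C7, and hydroxide then cleaves the remaining C2 carbonate and both aryl silyl ethers while the base-stable alkyl TBS ether at C8 stays.

Step 11
Reactants: 21 3,4-dibromo-5-{[6-(tert-butyldimethylsilyloxymethyl)-2,4-dihydroxy-3-methoxyphenyl]methyl}benzene-1,2-diol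
Product: 22 3,4-dibromo-5-{[2,4-dihydroxy-6-(hydroxymethyl)-3-methoxyphenyl]methyl}benzene-1,2-diol (CNP0333037.0)
Conditions: HF·pyridine, pyridine, THF, 0 °C to rt; aq. NaHCO3 work-up, extraction under argon
Reagents that add atoms: none
Why: Fluoride-mediated desilylation of a primary alkyl silyl ether under pyridine-buffered conditions that should not ionise the C8–O bond, so neither Friedel–Crafts closure onto C6' nor benzylic ether formation should compete.

Compound list
1 | vanillin (4-hydroxy-3-methoxybenzaldehyde) | COc1cc(C=O)ccc1O | starting material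
2 | 5-bromovanillin (3-bromo-4-hydroxy-5-methoxybenzaldehyde) | COc1cc(C=O)cc(Br)c1O | intermediate (not isolated)
3 | 2,3-dibromo-4-hydroxy-5-methoxybenzaldehyde | COc1cc(C=O)c(Br)c(Br)c1O | intermediate
4 | 2,3-dibromo-4,5-dihydroxybenzaldehyde | O=Cc1cc(O)c(O)c(Br)c1Br | intermediate
5 | 4,5-bis(tert-butyldimethylsilyloxy)-2,3-dibromobenzaldehyde | O=Cc1cc(O[Si](C)(C)C(C)(C)C)c(O[Si](C)(C)C(C)(C)C)c(Br)c1Br | intermediate
6 | tert-butyldimethyl(prop-2-yn-1-yloxy)silane | C#CCO[Si](C)(C)C(C)(C)C | starting material
7 | lithium acetylide of 6, LiC≡CCH2OTBS | [Li]C#CCO[Si](C)(C)C(C)(C)C | intermediate (not isolated)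
8 | 1-[4,5-bis(tert-butyldimethylsilyloxy)-2,3-dibromophenyl]-4-(tert-butyldimethylsilyloxy)but-2-yn-1-ol, racemic | OC(C#CCO[Si](C)(C)C(C)(C)C)c1cc(O[Si](C)(C)C(C)(C)C)c(O[Si](C)(C)C(C)(C)C)c(Br)c1Br | intermediate
9 | 1-[4,5-bis(tert-butyldimethylsilyloxy)-2,3-dibromophenyl]-4-(tert-butyldimethylsilyloxy)but-2-yn-1-one | O=C(C#CCO[Si](C)(C)C(C)(C)C)c1cc(O[Si](C)(C)C(C)(C)C)c(O[Si](C)(C)C(C)(C)C)c(Br)c1Br | intermediate
10 | methyl methoxyacetate | COCC(=O)OC | starting material
11 | lithium 1,2-dimethoxyethen-1-olate (lithium enolate of 10) | COC=C(O[Li])OC | intermediate (not isolated)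
12 | methyl 2-methoxy-3-oxobutanoate, racemic | COC(C(C)=O)C(=O)OC | intermediate
13 | methyl 2-methoxy-3-(trimethylsilyloxy)but-2-enoate, geometry not controlled | COC(=O)C(OC)=C(C)O[Si](C)(C)C | intermediate
14 | lithium 1,2-dimethoxy-3-(trimethylsilyloxy)buta-1,3-dien-1-olate | C=C(O[Si](C)(C)C)C(OC)=C(O[Li])OC | intermediate (not isolated)
15 | 1,2-dimethoxy-1,3-bis(trimethylsilyloxy)buta-1,3-diene, ketene acetal geometry not controlled | COC(O[Si](C)(C)C)=C(OC)C(=C)O[Si](C)(C)C | intermediate
16 | [4,5-bis(tert-butyldimethylsilyloxy)-2,3-dibromophenyl][2-(tert-butyldimethylsilyloxymethyl)-5,6-dimethoxy-4,6-bis(trimethylsilyloxy)cyclohexa-1,4-dien-1-yl]methanone, racemic | COC1=C(O[Si](C)(C)C)CC(CO[Si](C)(C)C(C)(C)C)=C(C(=O)c2cc(O[Si](C)(C)C(C)(C)C)c(O[Si](C)(C)C(C)(C)C)c(Br)c2Br)C1(OC)O[Si](C)(C)C | intermediate (not isolated)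
17 | [4,5-bis(tert-butyldimethylsilyloxy)-2,3-dibromophenyl][6-(tert-butyldimethylsilyloxymethyl)-2,4-dihydroxy-3-methoxyphenyl]methanone | COc1c(O)cc(CO[Si](C)(C)C(C)(C)C)c(C(=O)c2cc(O[Si](C)(C)C(C)(C)C)c(O[Si](C)(C)C(C)(C)C)c(Br)c2Br)c1O | intermediate
18 | 4-[4,5-bis(tert-butyldimethylsilyloxy)-2,3-dibromobenzoyl]-5-(tert-butyldimethylsilyloxymethyl)-2-methoxy-1,3-phenylene bis(ethyl carbonate) | CCOC(=O)Oc1cc(CO[Si](C)(C)C(C)(C)C)c(C(=O)c2cc(O[Si](C)(C)C(C)(C)C)c(O[Si](C)(C)C(C)(C)C)c(Br)c2Br)c(OC(=O)OCC)c1OC | intermediate (not isolated)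
19 | 6-{[4,5-bis(tert-butyldimethylsilyloxy)-2,3-dibromophenyl]methylidene}-3-(ethoxycarbonyloxy)-5-(tert-butyldimethylsilyloxymethyl)-2-methoxycyclohexa-2,4-dien-1-one, alkene geometry not defined | COC1=C(OC(=O)OCC)C=C(CO[Si](C)(C)C(C)(C)C)C(=Cc2cc(O[Si](C)(C)C(C)(C)C)c(O[Si](C)(C)C(C)(C)C)c(Br)c2Br)C1=O | intermediate (not isolated)
20 | 4-{[4,5-bis(tert-butyldimethylsilyloxy)-2,3-dibromophenyl]methyl}-5-(tert-butyldimethylsilyloxymethyl)-3-hydroxy-2-methoxyphenyl ethyl carbonate | CCOC(=O)Oc1cc(CO[Si](C)(C)C(C)(C)C)c(Cc2cc(O[Si](C)(C)C(C)(C)C)c(O[Si](C)(C)C(C)(C)C)c(Br)c2Br)c(O)c1OC | intermediate (not isolated)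
21 | 3,4-dibromo-5-{[6-(tert-butyldimethylsilyloxymethyl)-2,4-dihydroxy-3-methoxyphenyl]methyl}benzene-1,2-diol | COc1c(O)cc(CO[Si](C)(C)C(C)(C)C)c(Cc2cc(O)c(O)c(Br)c2Br)c1O | intermediate
22 | 3,4-dibromo-5-{[2,4-dihydroxy-6-(hydroxymethyl)-3-methoxyphenyl]methyl}benzene-1,2-diol (CNP0333037.0) | COc1c(O)cc(CO)c(Cc2cc(O)c(O)c(Br)c2Br)c1O | target

Total step count: 11 steps.
Longest linear sequence: 8 steps (steps 1, 2, 3, 4, 5, 9, 10, 11 from vanillin); the diene branch contributes steps 6, 7 and 8.

Steps most likely to fail

Step 9. The fully substituted ketene acetal terminus must bond to the alkyne carbon next to a hindered aroyl group, so the cycloaddition may be slower than hydrolysis or silyl transfer of the diene; aromatisation may also proceed partly with loss of silanol in place of methanol. The fallback makes the same two bonds one after the other by polar chemistry, setting out from ynone 9 and diene 15. A TiCl4-promoted Mukaiyama–Michael addition in CH2Cl2 at −78 °C should join the CH2 terminus of the diene to C4 and, after aqueous work-up, give the open-chain keto ester methyl 7-[4,5-bis(tert-butyldimethylsilyloxy)-2,3-dibromophenyl]-5-[(tert-butyldimethylsilyloxy)methyl]-2-methoxy-3,7-dioxohept-5-enoate F1. DBU in toluene would then deprotonate C3, and the resulting dienolate should close C5 onto the ester carbonyl in an intramolecular Claisen condensation that expels methanol and tautomerises to benzophenone 17, where the route is rejoined.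

Step 10. Hydride delivery to a carbonyl flanked by three ortho substituents may be slower than hydrolysis of the aryl carbonates, which would return the chelated, unreactive hydroxy ketone; the free catechol may also oxidise in the basic last stage. The fallback removes the C7 oxygen through a cation instead of a quinone methide, setting out from 17. LiBH4 in THF (0 °C to rt) should reduce the ketone to the benzhydrol [4,5-bis(tert-butyldimethylsilyloxy)-2,3-dibromophenyl][6-(tert-butyldimethylsilyloxymethyl)-2,4-dihydroxy-3-methoxyphenyl]methanol F2. Ionic hydrogenation with Et3SiH and CF3CO2H in CH2Cl2 at −40 °C, where the doubly benzylic, hydroxy-stabilised C7 cation should form far faster than the primary C8–O bond ionises, would give 2-{[4,5-bis(tert-butyldimethylsilyloxy)-2,3-dibromophenyl]methyl}-3-(tert-butyldimethylsilyloxymethyl)-6-methoxybenzene-1,5-diol, written here as 4-{[4,5-bis(tert-butyldimethylsilyloxy)-2,3-dibromophenyl]methyl}-5-(tert-butyldimethylsilyloxymethyl)-2-methoxybenzene-1,3-diol F3. HF·pyridine under the conditions of step 11 would then remove all three silyl groups and give the target 22 directly.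

Step 6. Proton transfer from the product to the ester enolate, self-condensation of the ester and O-acylation may all erode conversion in the crossed Claisen acylation. The fallback is aldol addition followed by oxidation, setting out from 10. The lithium enolate 11 (LiN(iPr)2, THF, −78 °C) is added to acetaldehyde to give methyl 3-hydroxy-2-methoxybutanoate F4 (diastereomer mixture, immaterial), which a Dess–Martin oxidation in CH2Cl2 should convert to keto ester 12, where the route is rejoined.

Further compounds
F1 | step 9 | methyl 7-[4,5-bis(tert-butyldimethylsilyloxy)-2,3-dibromophenyl]-5-[(tert-butyldimethylsilyloxy)methyl]-2-methoxy-3,7-dioxohept-5-enoate (alkene geometry not defined) | COC(=O)C(OC)C(=O)CC(CO[Si](C)(C)C(C)(C)C)=CC(=O)c1cc(O[Si](C)(C)C(C)(C)C)c(O[Si](C)(C)C(C)(C)C)c(Br)c1Br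
F2 | step 10 | [4,5-bis(tert-butyldimethylsilyloxy)-2,3-dibromophenyl][6-(tert-butyldimethylsilyloxymethyl)-2,4-dihydroxy-3-methoxyphenyl]methanol (racemic) | COc1c(O)cc(CO[Si](C)(C)C(C)(C)C)c(C(O)c2cc(O[Si](C)(C)C(C)(C)C)c(O[Si](C)(C)C(C)(C)C)c(Br)c2Br)c1O
F3 | step 10 | 4-{[4,5-bis(tert-butyldimethylsilyloxy)-2,3-dibromophenyl]methyl}-5-(tert-butyldimethylsilyloxymethyl)-2-methoxybenzene-1,3-diol | COc1c(O)cc(CO[Si](C)(C)C(C)(C)C)c(Cc2cc(O[Si](C)(C)C(C)(C)C)c(O[Si](C)(C)C(C)(C)C)c(Br)c2Br)c1O
F4 | step 6 | methyl 3-hydroxy-2-methoxybutanoate (diastereomer mixture) | COC(C(C)O)C(=O)OC
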